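## Retrosynthetic overview

1. The quinone ring is made last. Its C5=C6 unit is the only unsubstituted CH=CH of the ring and lies between the carbonyl carbons C1 and C4, so at the bis-allylic alcohol level it is the retron of a diene ring-closing metathesis. C2–C3 is carried as sp3 CH–CH2, and every diastereomer of the acyclic 4-alkylocta-1,7-diene-3,6-diol converges on the one flat ring after oxidation and aromatisation.
2. The diene-diol comes from the bis(Weinreb amide) of succinic acid: C-alkylation with the C20 allylic bromide, two vinyl additions, Luche reduction.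
3. The C20 bromide comes from a sulfone alkylation joining (R)-α-cyclogeranyl tolyl sulfone to C8 of a geraniol-derived (2E,6E)-allylic bromide (both E alkenes are bought with geraniol), then desulfonylation.
4. The ring methine comes from CBS reduction of 2,4,4-trimethylcyclohex-2-enone and a decarboxylative Claisen [3,3] shift that carries the carbinol chirality to the carbon next to the gem-dimethyl group.
5. Ring order: the trimethylcyclohexene ring is purchased; the six-membered ring of the quinone is closed in step 15 and brought to the quinone level in steps 16 and 17.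

Key step: step 15

Remarks on the chemistry:
- The ring methine is (R) as read from the given SMILES (the spatial arrangement of (R)-α-ionone); descriptors of intermediates follow from that.
- T stands for the group (2E,6E)-3,7-dimethyl-9-[(1R)-2,6,6-trimethylcyclohex-2-en-1-yl]nona-2,6-dien-1-yl.
- The starting materials 1, 3, 8, 17 and 18 are taken to be commercially available.

## Route

Step 1
Reactants: 1 2,4,4-trimethylcyclohex-2-en-1-one
Product: 2 (1S)-2,4,4-trimethylcyclohex-2-en-1-ol
Conditions: (R)-2-methyl-CBS-oxazaborolidine (10 mol %), BH3·SMe2, THF, −20 °C; MeOH quench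
Reagents that add atoms: none
Why: Corey–Bakshi–Shibata reduction, in which the oxazaborolidine tells the α-methylalkenyl flank (large) from the CH2 flank (small) of the ketone, so the (R)-catalyst should deliver hydride to the face that gives the (S)-carbinol, with 1,2-reduction favoured over hydroboration at low temperature.

Step 2
Reactants: 2 (1S)-2,4,4-trimethylcyclohex-2-en-1-ol; 3 (4-methylphenylsulfonyl)acetic acid
Product: 4 (1S)-2,4,4-trimethylcyclohex-2-en-1-yl (4-methylphenylsulfonyl)acetate
Conditions: N,N'-diisopropylcarbodiimide, DMAP (5 mol %), CH2Cl2, 0 °C → rt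
Reagents that add atoms: none
Why: Steglich-type carbodiimide esterification at oxygen, which leaves the carbinol configuration untouched.

Step 3
Reactants: 4 (1S)-2,4,4-trimethylcyclohex-2-en-1-yl (4-methylphenylsulfonyl)acetate
Product: 7 1-methyl-4-{[(1R)-2,6,6-trimethylcyclohex-2-en-1-yl]methylsulfonyl}benzene, via silyl ketene acetal 5 (not isolated), via trimethylsilyl ester 6 (not isolated)
Conditions: N,O-bis(trimethylsilyl)acetamide (0.2 equiv), KOAc (0.1 equiv), toluene, 110 °C
Reagents that add atoms: none
Why: Decarboxylative Claisen rearrangement (Ireland–Claisen-type [3,3] shift of the silyl ketene acetal, then acetate-triggered desilylation and loss of CO2); the shift is suprafacial, so the C1–O chirality of 4 is carried to the new C–C bond at C3 and should give the (R) ring methine.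

Step 4
Reactants: 8 geraniol
Product: 9 tert-butyl{[(2E)-3,7-dimethylocta-2,6-dien-1-yl]oxy}dimethylsilane
Conditions: TBSCl, imidazole, DMF, 0 °C → rt
Reagents that add atoms: tert-butyldimethylsilyl chloride, CC(C)(C)[Si](C)(C)Cl
Why: Standard silylation of a primary allylic alcohol, giving an ether that withstands the sulfone carbanion and the amalgam reduction.

Step 5
Reactants: 9 tert-butyl{[(2E)-3,7-dimethylocta-2,6-dien-1-yl]oxy}dimethylsilane
Product: 10 (2E,6E)-8-(tert-butyldimethylsilyloxy)-2,6-dimethylocta-2,6-dien-1-ol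
Conditions: SeO2 (0.2 equiv), t-BuOOH (3 equiv), salicylic acid (0.1 equiv), CH2Cl2, rt
Reagents that add atoms: tert-butyl hydroperoxide, CC(C)(C)OO; selenium dioxide (catalytic oxygen carrier), O=[Se]=O
Why: Sharpless–Umbreit allylic hydroxylation (ene reaction then [2,3] shift), which should oxidise the E methyl group of the distal, more electron-rich alkene because the proximal alkene is deactivated by the allylic oxygen.

Step 6
Reactants: 10 (2E,6E)-8-(tert-butyldimethylsilyloxy)-2,6-dimethylocta-2,6-dien-1-ol
Product: 11 {[(2E,6E)-8-bromo-3,7-dimethylocta-2,6-dien-1-yl]oxy}(tert-butyl)dimethylsilane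
Conditions: CBr4, PPh3, CH2Cl2, −10 °C
Reagents that add atoms: carbon tetrabromide, BrC(Br)(Br)Br
Why: Appel bromination of a primary allylic alcohol through the alkoxyphosphonium salt, an SN2 event that should keep the E geometry.

Step 7
Reactants: 7 1-methyl-4-{[(1R)-2,6,6-trimethylcyclohex-2-en-1-yl]methylsulfonyl}benzene; 11 {[(2E,6E)-8-bromo-3,7-dimethylocta-2,6-dien-1-yl]oxy}(tert-butyl)dimethylsilane
Product: 13 tert-butyl{[(2E,6E)-3,7-dimethyl-9-(4-methylphenylsulfonyl)-9-((1R)-2,6,6-trimethylcyclohex-2-en-1-yl)nona-2,6-dien-1-yl]oxy}dimethylsilane, via lithiated sulfone 12 (not isolated)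
Conditions: n-BuLi (1.05 equiv), THF, −78 °C; then 11, −78 → −20 °C
Reagents that add atoms: none
Why: Alkylation of an α-sulfonyl carbanion with a primary allylic bromide (SN2, no allylic transposition, E geometry kept); the new sulfone-bearing centre forms as a mixture and is removed in step 8.

Step 8
Reactants: 13 tert-butyl{[(2E,6E)-3,7-dimethyl-9-(4-methylphenylsulfonyl)-9-((1R)-2,6,6-trimethylcyclohex-2-en-1-yl)nona-2,6-dien-1-yl]oxy}dimethylsilane (the C9 sulfone of step 7)
Product: 14 tert-butyl{[(2E,6E)-3,7-dimethyl-9-((1R)-2,6,6-trimethylcyclohex-2-en-1-yl)nona-2,6-dien-1-yl]oxy}dimethylsilane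
Conditions: Na(Hg) (6 % Na), Na2HPO4, MeOH/THF, −20 → 0 °C
Reagents that add atoms: none
Why: Reductive desulfonylation by single-electron transfer from sodium amalgam, which cleaves the C–S bond and protonates the carbanion without touching the trisubstituted alkenes or the silyl ether.

Step 9
Reactants: 14 tert-butyl{[(2E,6E)-3,7-dimethyl-9-((1R)-2,6,6-trimethylcyclohex-2-en-1-yl)nona-2,6-dien-1-yl]oxy}dimethylsilane (the silyl ether of step 8)
Product: 15 (2E,6E)-3,7-dimethyl-9-[(1R)-2,6,6-trimethylcyclohex-2-en-1-yl]nona-2,6-dien-1-ol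
Conditions: Bu4NF, THF, 0 °C → rt
Reagents that add atoms: none
Why: Fluoride-driven desilylation, resting on the strength of the Si–F bond.

Step 10
Reactants: 15 (2E,6E)-3,7-dimethyl-9-[(1R)-2,6,6-trimethylcyclohex-2-en-1-yl]nona-2,6-dien-1-ol
Product: 16 (2E,6E)-1-bromo-3,7-dimethyl-9-[(1R)-2,6,6-trimethylcyclohex-2-en-1-yl]nona-2,6-diene
Conditions: CBr4, PPh3, CH2Cl2, −20 → 0 °C; used crude
Reagents that add atoms: carbon tetrabromide, BrC(Br)(Br)Br
Why: Appel bromination as in step 6, the way geranyl-type bromides are made with retention of the E alkene.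

Step 11
Reactants: 17 butanedioyl dichloride; 18 N,O-dimethylhydroxylamine hydrochloride (2.2 equiv)
Product: 19 N1,N4-dimethoxy-N1,N4-dimethylbutanediamide
Conditions: pyridine (5 equiv), CH2Cl2, 0 °C → rt
Reagents that add atoms: N,O-dimethylhydroxylamine hydrochloride (the second equivalent of 18), CNOC.Cl
Why: Acylation of the amine by the acid chloride (Schotten–Baumann-type amide formation) at both acyl chloride ends, so two molecules of 18 are built into 19 while pyridine takes up the four equivalents of HCl.

Step 12
Reactants: 19 N1,N4-dimethoxy-N1,N4-dimethylbutanediamide (2.5 equiv); 16 (2E,6E)-1-bromo-3,7-dimethyl-9-[(1R)-2,6,6-trimethylcyclohex-2-en-1-yl]nona-2,6-diene (the C20 bromide T-Br)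
Product: 21 2-T-N1,N4-dimethoxy-N1,N4-dimethylbutanediamide, via lithium enolate 20 (not isolated)
Conditions: LiN(iPr)2 (2.3 equiv), THF, −78 °C; then 16, −78 → −30 °C
Reagents that add atoms: none
Why: SN2 alkylation of an amide enolate by a primary allylic bromide, with 19 in excess to suppress dialkylation; the new C2 centre is uncontrolled and is erased in step 17.

Step 13
Reactants: 21 2-T-N1,N4-dimethoxy-N1,N4-dimethylbutanediamide
Product: 22 4-T-octa-1,7-diene-3,6-dione
Conditions: CH2=CHMgBr (5 equiv), THF, −10 → 0 °C; inverse quench into cold 1 M HCl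
Reagents that add atoms: vinylmagnesium bromide (two equivalents are incorporated), C=C[Mg]Br
Why: Weinreb ketone synthesis at both amides, the chelated tetrahedral adducts preventing over-addition and the acidic inverse quench keeping the released amine from adding to the vinyl ketones.

Step 14
Reactants: 22 4-T-octa-1,7-diene-3,6-dione
Product: 23 4-T-octa-1,7-diene-3,6-diol (mixture of diastereomers)
Conditions: NaBH4, CeCl3·7H2O, MeOH, −40 °C
Reagents that add atoms: none
Why: Luche reduction, selective for 1,2-addition to both enones; the two carbinol centres form without control and are erased in step 16.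

Step 15
Reactants: 23 4-T-octa-1,7-diene-3,6-diol
Product: 24 5-T-cyclohex-2-ene-1,4-diol (mixture of diastereomers)
Conditions: RuCl2(PCy3)2(=CHPh) (first-generation Grubbs catalyst, 5 mol %), CH2Cl2 (0.005 M), 40 °C, open to an argon stream
Reagents that add atoms: none
Why: Alkene metathesis by the Chauvin mechanism: the ruthenium benzylidene exchanges onto a terminal vinyl group, most readily the C7=C8 vinyl whose carbinol C6 is flanked by the unbranched C5 methylene, and the new alkylidene adds across the C1=C2 vinyl group through a ruthenacyclobutane whose cycloreversion releases ethylene and the ring alkene. The closest known reaction type is the ring-closing metathesis of octa-1,7-diene-3,6-diols and their polyol relatives to cyclohex-2-ene-1,4-diols, as used for conduritols. The one ring closed is the six-membered carbocycle of the future quinone, closed by forming the C=C bond between C2 and C7 of the octadiene, which become the unsubstituted CH=CH between the two carbonyl carbons; the endocyclic alkene can only be cis. No new stereocentre arises, and the three uncontrolled centres of 23 are cleared in steps 16 and 17, so all eight diastereomers of 23 converge on one product. The step needs chemoselectivity for the two monosubstituted alkenes over the three trisubstituted ones, above all over the first chain alkene, which could close a cyclopentene with the C1=C2 vinyl group and cut off the chain; this rests on the low reactivity of RuCl2(PCy3)2(=CHPh) toward trisubstituted alkenes, on the activation of both vinyl groups by their allylic hydroxyl groups and on high dilution against oligomerisation.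

Step 16
Reactants: 24 5-T-cyclohex-2-ene-1,4-diol
Product: 25 5-T-cyclohex-2-ene-1,4-dione
Conditions: Dess–Martin periodinane (2.5 equiv), CH2Cl2, 0 °C → rt; filtered through a short pad and used crude
Reagents that add atoms: none
Why: Dess–Martin oxidation of both secondary allylic alcohols, which removes the two carbinol stereocentres and gives the keto tautomer of the hydroquinone.

Step 17
Reactants: 25 5-T-cyclohex-2-ene-1,4-dione
Product: 27 2-T-cyclohexa-2,5-diene-1,4-dione (the target), via hydroquinone 26 (not isolated)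
Conditions: Et3N (0.1 equiv), CH2Cl2, rt, Ar; then Ag2O, Na2SO4, rt
Reagents that add atoms: none
Why: Amine-catalysed double enolisation aromatises the ene-dione, as it does for Diels–Alder adducts of quinones, and Ag2O then oxidises the hydroquinone to the quinone, leaving the remote (R) methine as the only stereocentre.

## Compound list

1 | 2,4,4-trimethylcyclohex-2-en-1-one | CC1=CC(C)(C)CCC1=O | starting material
2 | (1S)-2,4,4-trimethylcyclohex-2-en-1-ol | O[C@@H]1C(C)=CC(C)(C)CC1 | intermediate
3 | (4-methylphenylsulfonyl)acetic acid | Cc1ccc(cc1)S(=O)(=O)CC(=O)O | starting material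
4 | (1S)-2,4,4-trimethylcyclohex-2-en-1-yl (4-methylphenylsulfonyl)acetate | Cc1ccc(cc1)S(=O)(=O)CC(=O)O[C@@H]1C(C)=CC(C)(C)CC1 | intermediate
5 | trimethylsilyl ketene acetal of 4 (not isolated) | Cc1ccc(cc1)S(=O)(=O)C=C(O[Si](C)(C)C)O[C@@H]1C(C)=CC(C)(C)CC1 | intermediate
6 | trimethylsilyl 2-(4-methylphenylsulfonyl)-2-[(1R)-2,6,6-trimethylcyclohex-2-en-1-yl]acetate (not isolated) | Cc1ccc(cc1)S(=O)(=O)C(C(=O)O[Si](C)(C)C)[C@H]1C(C)=CCCC1(C)C | intermediate
7 | 1-methyl-4-{[(1R)-2,6,6-trimethylcyclohex-2-en-1-yl]methylsulfonyl}benzene | Cc1ccc(cc1)S(=O)(=O)C[C@H]1C(C)=CCCC1(C)C | intermediate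
8 | geraniol | CC(C)=CCC/C(C)=C/CO | starting material
9 | tert-butyl{[(2E)-3,7-dimethylocta-2,6-dien-1-yl]oxy}dimethylsilane | CC(C)=CCC/C(C)=C/CO[Si](C)(C)C(C)(C)C | intermediate
10 | (2E,6E)-8-(tert-butyldimethylsilyloxy)-2,6-dimethylocta-2,6-dien-1-ol | OC/C(C)=C/CC/C(C)=C/CO[Si](C)(C)C(C)(C)C | intermediate
11 | {[(2E,6E)-8-bromo-3,7-dimethylocta-2,6-dien-1-yl]oxy}(tert-butyl)dimethylsilane | BrC/C(C)=C/CC/C(C)=C/CO[Si](C)(C)C(C)(C)C | intermediate
12 | α-lithio derivative of sulfone 7 (not isolated) | [Li]C(S(=O)(=O)c1ccc(C)cc1)[C@H]1C(C)=CCCC1(C)C | intermediate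
13 | tert-butyl{[(2E,6E)-3,7-dimethyl-9-(4-methylphenylsulfonyl)-9-((1R)-2,6,6-trimethylcyclohex-2-en-1-yl)nona-2,6-dien-1-yl]oxy}dimethylsilane (C9 epimers) | Cc1ccc(cc1)S(=O)(=O)C(C/C(C)=C/CC/C(C)=C/CO[Si](C)(C)C(C)(C)C)[C@H]1C(C)=CCCC1(C)C | intermediate
14 | tert-butyl{[(2E,6E)-3,7-dimethyl-9-((1R)-2,6,6-trimethylcyclohex-2-en-1-yl)nona-2,6-dien-1-yl]oxy}dimethylsilane | CC(C)(C)[Si](C)(C)OC/C=C(C)/CC/C=C(C)/CC[C@H]1C(C)=CCCC1(C)C | intermediate
15 | (2E,6E)-3,7-dimethyl-9-[(1R)-2,6,6-trimethylcyclohex-2-en-1-yl]nona-2,6-dien-1-ol | OC/C=C(C)/CC/C=C(C)/CC[C@H]1C(C)=CCCC1(C)C | intermediate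
16 | (2E,6E)-1-bromo-3,7-dimethyl-9-[(1R)-2,6,6-trimethylcyclohex-2-en-1-yl]nona-2,6-diene | BrC/C=C(C)/CC/C=C(C)/CC[C@H]1C(C)=CCCC1(C)C | intermediate
17 | butanedioyl dichloride | ClC(=O)CCC(Cl)=O | starting material
18 | N,O-dimethylhydroxylamine hydrochloride | CNOC.Cl | starting material
19 | N1,N4-dimethoxy-N1,N4-dimethylbutanediamide | CON(C)C(=O)CCC(=O)N(C)OC | intermediate
20 | lithium enolate of 19 (not isolated) | CON(C)C(=O)CC=C(O[Li])N(C)OC | intermediate
21 | 2-T-N1,N4-dimethoxy-N1,N4-dimethylbutanediamide (C2 epimers) | CON(C)C(=O)CC(C/C=C(C)/CC/C=C(C)/CC[C@H]1C(C)=CCCC1(C)C)C(=O)N(C)OC | intermediate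
22 | 4-T-octa-1,7-diene-3,6-dione | C=CC(=O)CC(C/C=C(C)/CC/C=C(C)/CC[C@H]1C(C)=CCCC1(C)C)C(=O)C=C | intermediate
23 | 4-T-octa-1,7-diene-3,6-diol (diastereomer mixture) | C=CC(O)CC(C/C=C(C)/CC/C=C(C)/CC[C@H]1C(C)=CCCC1(C)C)C(O)C=C | intermediate
24 | 5-T-cyclohex-2-ene-1,4-diol (diastereomer mixture) | OC1C=CC(O)C(C/C=C(C)/CC/C=C(C)/CC[C@H]2C(C)=CCCC2(C)C)C1 | intermediate
25 | 5-T-cyclohex-2-ene-1,4-dione | O=C1C=CC(=O)C(C/C=C(C)/CC/C=C(C)/CC[C@H]2C(C)=CCCC2(C)C)C1 | intermediate
26 | 2-T-benzene-1,4-diol (not isolated) | Oc1ccc(O)c(C/C=C(C)/CC/C=C(C)/CC[C@H]2C(C)=CCCC2(C)C)c1 | intermediate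
27 | 2-[(2E,6E)-3,7-dimethyl-9-((1R)-2,6,6-trimethylcyclohex-2-en-1-yl)nona-2,6-dien-1-yl]cyclohexa-2,5-diene-1,4-dione | CC1=CCCC(C)(C)[C@H]1CC/C(C)=C/CC/C(C)=C/CC1=CC(=O)C=CC1=O | target

## Step count and risks

Total step count: 17. Longest linear sequence: 13 steps (1, 2, 3, 7, 8, 9, 10, 12, 13, 14, 15, 16, 17 from enone 1; the same length from geraniol through 4, 5, 6).

Steps most likely to fail:

1. Step 15. The ruthenium alkylidene, once it sits on the C1=C2 vinyl group, may engage the nearest trisubstituted chain alkene and close a cyclopentene with loss of the terpenoid chain, or intermolecular metathesis may outrun ring closure. The fallback sets out from bromide 16 and gives up making the ring. 1,4-Dimethoxybenzene is lithiated with n-BuLi and TMEDA in THF at 0 °C to 2,5-dimethoxyphenyllithium F1. In the presence of CuBr·SMe2 this is coupled with 16 at −78 → 0 °C (SN2, E geometry kept) to 2-T-1,4-dimethoxybenzene F2. Oxidative demethylation with (NH4)2Ce(NO3)6 in MeCN/H2O at 0 °C gives the quinone, so the fallback comes back to the route at 27.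

2. Step 3. The [3,3] shift must form a bond at the carbon next to the gem-dimethyl group and may be too slow, so that thermal elimination of the allylic ester to a diene, or ionisation with loss of enantiopurity, takes over. The fallback sets out from alcohol 2. O-Alkylation with KH and Bu3SnCH2I in THF gives tributyl{[(1S)-2,4,4-trimethylcyclohex-2-en-1-yl]oxymethyl}stannane F3. Tin–lithium exchange with n-BuLi at −78 °C triggers a Still–Wittig [2,3] rearrangement, suprafacial like the Claisen shift, to [(1R)-2,6,6-trimethylcyclohex-2-en-1-yl]methanol F4. Hata thioetherification with bis(4-methylphenyl) disulfide and Bu3P gives 1-methyl-4-{[(1R)-2,6,6-trimethylcyclohex-2-en-1-yl]methylsulfanyl}benzene F5. Chemoselective oxidation at sulfur with H2O2 and catalytic (NH4)6Mo7O24 in EtOH at 0 °C gives the sulfone, so the fallback comes back to the route at 7.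

3. Step 13. The bis(vinyl ketone) may polymerise, or suffer conjugate addition of the released N,O-dimethylhydroxylamine or of excess Grignard reagent, during reaction and quench. The fallback sets out from 21 and avoids the vinyl ketones. Reduction of both Weinreb amides with iBu2AlH in THF at −78 °C gives 2-T-butanedial F6, which is used crude. Addition of excess CH2=CHMgBr at −78 → 0 °C gives the diol directly, so the fallback comes back to the route at 23 and makes step 14 unnecessary.

Further compounds
F1 | step 15 | 2,5-dimethoxyphenyllithium | [Li]c1cc(OC)ccc1OC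
F2 | step 15 | 2-[(2E,6E)-3,7-dimethyl-9-((1R)-2,6,6-trimethylcyclohex-2-en-1-yl)nona-2,6-dien-1-yl]-1,4-dimethoxybenzene | COc1ccc(OC)c(C/C=C(C)/CC/C=C(C)/CC[C@H]2C(C)=CCCC2(C)C)c1
F3 | step 3 | tributyl{[(1S)-2,4,4-trimethylcyclohex-2-en-1-yl]oxymethyl}stannane | CCCC[Sn](CCCC)(CCCC)CO[C@@H]1C(C)=CC(C)(C)CC1
F4 | step 3 | [(1R)-2,6,6-trimethylcyclohex-2-en-1-yl]methanol | OC[C@H]1C(C)=CCCC1(C)C
F5 | step 3 | 1-methyl-4-{[(1R)-2,6,6-trimethylcyclohex-2-en-1-yl]methylsulfanyl}benzene | Cc1ccc(cc1)SC[C@H]1C(C)=CCCC1(C)C
F6 | step 13 | 2-[(2E,6E)-3,7-dimethyl-9-((1R)-2,6,6-trimethylcyclohex-2-en-1-yl)nona-2,6-dien-1-yl]butanedial | O=CCC(C/C=C(C)/CC/C=C(C)/CC[C@H]1C(C)=CCCC1(C)C)C=O
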